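Open the ledger on the theta run. Starting material is the limiting reagent there, so each mole of it must stand in some entry, and the flasks below are then entered in the same books.

| flask | starting material | partner | protic impurity | free catalyst | temperature | remark | time |
|---|---|---|---|---|---|---|---|
| zeta | 0.22 M | 1.2 equiv | 0.22 M | 5 mol% | 32 °C | run made earlier |  |
| eta | 0.22 M | 3.9 equiv | 0.22 M | 5 mol% | 49 °C | run made earlier |  |
| theta | 0.22 M | 1.5 equiv | 0.22 M | 4.2 mol% | 32 °C | run made earlier |  |
| south | 0.40 M | 1.50 equiv | 0.0600 M | 8 mol% | 25 °C |  | 2.5 min |
| west | 0.30 M | 6.00 equiv | 0.0600 M | 5 mol% | 25 °C |  | 2.5 min |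
| north-west | 0.15 M | 1.50 equiv | 0.220 M | 10 mol% | 25 °C |  | 2.5 min |
| north | 0.22 M | 1.50 equiv | 0.220 M | 5 mol% | 25 °C |  | 2.5 min |
| north-east | 0.22 M | 1.50 equiv | 0.220 M | 3 mol% | 55 °C |  | 2.5 min |

| run | time / s | target / % | starting material / % |
|---|---|---|---|
| zeta | 20.0 | 14 | 56 |
| zeta | 40.0 | 19 | 37 |
| zeta | 50.0 | 25 | 31 |
| zeta | 80.0 | 27 | 20 |
| zeta | 120 | 31 | 17 |
| eta | 10.0 | 14 | 44 |
| eta | 12.0 | 16 | 43 |
| eta | 15.0 | 18 | 38 |
| eta | 25.0 | 19 | 32 |
| eta | 40.0 | 26 | 28 |
| theta | 20.0 | 13 | 56 |
| theta | 40.0 | 20 | 36 |
| theta | 60.0 | 26 | 31 |
| theta | 80.0 | 28 | 20 |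
| theta | 120 | 31 | 19 |

(scatter of a reading: 1.5 percentage points)

- the flasks by amount of target, in percent of the starting material charged, highest first, at 2.5 min (south / west / north-west / north / north-east)
- the same order at 15 s (south / west / north-west / north / north-east)
- the amount of target, in percent of the starting material charged of the flask you put first, at 2.5 min
- the amount of target, in percent of the starting material charged of the flask you put last, at 2.5 min

- no earlier run changes the charge of protic impurity; that part of a forecast is a guess

Close theta at 120 s: 31% stands as target and 19% as starting material, so an unnamed loss holds 50.0%. Divide that loss by the target to get 1.61. Now assume the loss runs as c(starting material) × c(protic impurity) and the target as c(starting material) × c(free catalyst). In the ratio of the two rates c(starting material) cancels, so the integral closes at once: loss = toll × target.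

Take both concentrations at their charges. Theta's readings then give 0.0677, the toll coefficient: a selectivity factor, the loss per target for each unit of c(protic impurity)/c(free catalyst). The readings of zeta give 0.0839 at the same 32 °C as theta, and those of eta give 0.0885 at 49 °C, which lies closer to zeta than zeta lies to theta, so carry no temperature term. Keep theta's value, as theta has the partner charge of south and north. The place of the impurity in the toll is a guess, and so is leaving partner out of it.

Multiply by each flask's c(protic impurity)/c(free catalyst). The tolls are south 0.127, west 0.271, north-west 0.994, north 1.35 and north-east 2.26. Enter theta's 19% as starting material left in each flask, which is another guess, and divide the consumed charge by one plus the toll. My ledger closes at 2.5 min with target at south 71.9%, west 63.7%, north-west 40.6%, north 34.5% and north-east 24.8%. It says nothing about 15 s.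

The forecast reads south > west > north-east > north > north-west at 2.5 min and south > west > north-east > north > north-west at 15 s, with 87% first and 27% last. South stands higher there than in my ledger, and we part on the places of north-west and north-east; of north-east it says: “North-east dumps SM quickly, then slowly converts the rest”.

The simulation gives south > west > north-west > north > north-east at 2.5 min, from 59.7% down to 25.1%, and south > west > north-east > north-west > north at 15 s. South ends 12 percentage points below my ledger, and it holds 15.3% as dormant form beside 7.51% as quenched substrate. Its toll of 0.127 stands against a loss per target of 0.386, counted as in theta, and of that loss quenched substrate per target makes 0.126.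

    starting material + protic impurity → quenched substrate (k = 0.0320 L mol⁻¹ s⁻¹, Ea = 41.0 kJ mol⁻¹)
    starting material + free catalyst → catalyst intermediate A (k = 1.30 L mol⁻¹ s⁻¹, Ea = 35.0 kJ mol⁻¹)
    partner + catalyst intermediate A → catalyst intermediate B (k = 1.00 L mol⁻¹ s⁻¹, Ea = 53.0 kJ mol⁻¹)
    2 free catalyst → spent catalyst (k = 1.70 L mol⁻¹ s⁻¹, Ea = 49.0 kJ mol⁻¹)
    catalyst intermediate B → free catalyst + target (k = 18.0 s⁻¹, Ea = 53.0 kJ mol⁻¹)
    starting material ⇌ dormant form (K = 0.810, k = 0.00490 s⁻¹, Ea = 94.0 kJ mol⁻¹, ΔH = −11.0 kJ mol⁻¹)
    (constants at 25 °C)

The neighbour of south charged with 0.15 M of protic impurity has a toll of 0.318, and the ledger gives target 61.5%. Computed, it holds 55.6% target and 13.4% starting material, a loss per target of 0.558, and of that loss its 17.3% quenched substrate makes 0.312 per target.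

The data stem from a simulated flask for an exercise; the scatter is artificial.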